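## Analysis of the target

Piscisoflavone A (15) is an isoflavone: a chromen-4-one (ring A fused to the pyranone ring C) that carries the aryl ring B at C3. Ring A bears only the 7-hydroxyl. Ring B has C1' bonded to C3, hydroxyls at C2' and C4', a 3-methylbut-2-enyl (prenyl) group at C3' between them, a methoxyl at C5' and a single hydrogen at C6'. There is no stereocentre, and the only alkene outside the ring system ends in two methyl groups, so no configuration has to be set.

The sensitive part is the prenyl group flanked by two phenols. Strong acid closes it onto either oxygen to a dimethylchroman, and electrophilic halogen or oxidants attack the alkene and the electron-rich ring B. The hard parts are the ordered placement of four different substituents on ring B and the union of C3 with a hindered, ortho-oxygenated ring B at the chromone oxidation level.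

The strategy rests on one feature. Cutting ring C at C3–C4 and O1–C2 leaves C4 as the carbon of a ring-A aldehyde and C3 as the carbon of a ring-B aryl ketone, with C2 as the methylene between O1 and C3. Both C3 and C4 are then electrophilic carbonyl carbons, so the C3–C4 bond requires an acyl anion equivalent at C4, and the C2=C3 double bond can arise by loss of water from the C3 carbinol so formed.

## Retrosynthetic reasoning

**15 from 14.** The three phenols are unmasked last by cutting the acetal C–O bonds of the methoxymethyl ethers of isoflavone 14. Acid is the reagent the prenyl group tolerates least, so it is kept to one mild, separate operation on the finished skeleton.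

**14 from 13.** The C2=C3 double bond is traced back to the tertiary C3 alcohol of hydroxychromanone 13. Only C2 carries hydrogens next to C3, so elimination can lead only to the chromone. This turns C3 into an sp3 carbinol, the natural outcome of a carbonyl addition.

**13 from 12 (key disconnection).** The C3–C4 bond is cut, opening ring C to keto aldehyde 12. Cuts at C3–C1' or C4–C4a would need cross-coupling or acid-mediated acylation on sensitive rings; this cut instead lets ring B arrive complete as a plain aryl ketone, with C2, C3 and C4 all present in an open chain. The forward reaction has to invert the polarity of the aldehyde carbon C4 and add it to the ketone carbon C3 without enolising the acidic C2 methylene.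

**12 from 9 and 11.** The O1–C2 ether bond is cut to the phenol of salicylaldehyde 11 and the α-chloro ketone 9. The forward step is a phenoxide alkylation, run mildly enough that 12 does not condense with itself.

**11 from 10.** The 4-hydroxyl of 10 is masked selectively; the 2-hydroxyl is held in a hydrogen bond to the aldehyde and stays free for the ether formation.

**9 from 5 and 6.** The C1'–C(=O) bond is cut to aryllithium 7, drawn from arene 5, and amide 6, which delivers C3, C2 and the chlorine in one piece. Halogenating a ring-B acetophenone was rejected: electrophilic halogen would meet the prenyl alkene, and the acid released would cleave the acetals.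

**5 from 2 and 3.** The aryl–prenyl bond is cut to aryllithium 4 and allylic bromide 3. The position between the two acetal oxygens of 2 is the most acidic one, so the regiochemistry is certain. Electrophilic prenylation of a free resorcinol would give C- and O-alkylation mixtures.

**2 from 1.** The methoxymethyl ethers serve twice: as protecting groups, and as the directing groups for both metalations.

## Alternatives that were turned down

**Alternative 1:** Ring B is taken apart at C5'–C6', C1'–C2' and C2'–C3'. C1' and C6' come from the terminal alkyne of 3-ethynyl-7-(methoxymethoxy)chromen-4-one A2, C2' from a carbonyl ligand, and C3', C4' and C5' from the alkenyl(methoxy)carbene complex A3 of Cr(CO)5.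
- Forward key step: warming A2 with A3 would run a Dötz benzannulation (alkyne insertion into the chromium–carbene bond, CO insertion to a vinylketene, electrocyclic closure, tautomerisation) to phenol A1. Removing two methoxymethyl ethers would then give 15.
- For it: the para relation of the new C2' hydroxyl and the C5' methoxyl is exactly what this annulation produces, and the terminal alkyne places the chromone next to the new phenol. Ring C is already a chromone, so no dehydration is needed; on the end game this plan is stronger than the chosen one.
- Against it: the metal is stoichiometric. A3 must carry an acetal oxygen on its α-carbon and a skipped diene, which makes it delicate to prepare and handle, and its prenyl alkene can intercept the vinylcarbene intermediate. A2 is an alkyne cross-conjugated with an enone whose C2 is a Michael acceptor, a class for which cyclobutenone, indene and furan side paths gain weight. A2 also costs about four steps through a 3-iodochromone.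
- Comparison: the chosen route gives up direct entry at the chromone level. In exchange it has a catalytic, metal-free key step on a substrate class where that reaction is established, and a ring B that is bought as an arene and decorated by two directed metalations.

**Alternative 2:** Ring B is cut at C3'–C4' and C4'–C5'. C4' is supplied by carbon monoxide and the other five ring carbons by the tertiary propargylic acetate A5, a 3-acetoxy-1,4-enyne whose alkyne carries the prenyl group and whose alkene ends in the methoxy-bearing C5'.
- Forward key step: under [Rh(CO)2Cl]2 and CO the acetate would shift from C1' to C2', the resulting rhodium vinylcarbene would engage the methoxyvinyl unit, and CO insertion, reductive elimination and tautomerisation would give deoxybenzoin A4.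
- For it: the metal is catalytic and CO serves as a one-carbon unit. The C2' acetate and C4' phenol emerge already differentiated; on this point it is stronger than the chosen route, although the target does not need that differentiation.
- Against it: A4 still lacks C2. Ring C must be built afterwards by freeing the ring-A ortho phenol, inserting one carbon, cyclising, and removing acetate and acetals, three to four steps after the key step. A5 combines a tertiary acetate β to an aryl ketone (prone to elimination), an enol ether and a skipped enyne, and a heteroatom-substituted alkene terminus lies outside what this annulation is known to accept.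
- Comparison: the chosen route is shorter, keeps ring B as a purchased arene, and closes ring C in the key step itself.

**Alternative 3:** Ring C is cut at O1–C8a and C4–C4a. Ring A comes as the aryne released from silyl triflate A8, and ring B with C2, C3 and C4 as hydroxyacrylate A7.
- Forward key step: fluoride would generate the aryne, the enolate oxygen of A7 would add to the aryne carbon remote from bromine (C8a), and the aryl anion formed next to bromine (C4a) would attack the ester to close chromone A6. Hydrodebromination and acetal cleavage would follow.
- For it: the plan is convergent and, like alternative 1, arrives directly at the chromone oxidation level, where it is stronger than the chosen route.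
- Against it: enolates of the 1,3-dicarbonyl type normally attack arynes through carbon, which leads to acyl–alkylation, not the O-arylation needed here. Regiocontrol is paid for with a bromine at C5 that the target lacks and that must be removed without reducing the prenyl alkene. A8 needs four to five steps, and A7 requires ring B as an arylacetic ester, a longer preparation than that of chloro ketone 9.
- Comparison: the chosen route needs no auxiliary atom, its chemoselectivity follows from the substrate (one aldehyde, one tethered ketone), and both fragments are reached in one to three steps.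

Key step: step 6

Remark on the chemistry: the target has no stereocentre, so the only stereocentre of the route (C3 of 13) is carried as a racemate and removed in step 7. Compounds 1, 3, 6 and 10 are taken as purchased.

## Route

Step 1
Reactants: 1 4-methoxyresorcinol (4-methoxybenzene-1,3-diol)
Product: 2 1-methoxy-2,4-bis(methoxymethoxy)benzene
Conditions: NaH (2.5 equiv), MOMCl (2.4 equiv), DMF, 0 °C → rt
Reagents that add atoms: chloromethyl methyl ether (MOMCl), COCCl
Why: Williamson-type alkylation of both phenoxides gives the bis(methoxymethyl) ether. The acetal oxygens are needed as directing groups for both metalations and come off under mild acid at the end.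

Step 2
Reactants: 2 1-methoxy-2,4-bis(methoxymethoxy)benzene; 3 prenyl bromide (1-bromo-3-methylbut-2-ene)
Product: 5 1-methoxy-2,4-bis(methoxymethoxy)-3-(3-methylbut-2-enyl)benzene, via the C3 aryllithium 4 (not isolated)
Conditions: n-BuLi (1.1 equiv), THF, 0 °C → rt; then CuBr·SMe2 (10 mol %), 3, −78 °C → rt
Reagents that add atoms: none
Why: Directed ortho-metalation: the C3–H between the two OMOM groups is the most acidic and is chelated from both sides, so lithiation should occur only there. Copper-catalysed allylic substitution at the primary carbon of 3 should then give the linear prenyl group, since the other allyl terminus is disubstituted.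

Step 3
Reactants: 5 1-methoxy-2,4-bis(methoxymethoxy)-3-(3-methylbut-2-enyl)benzene; 6 2-chloro-N-methoxy-N-methylacetamide
Product: 9 2-chloro-1-[5-methoxy-2,4-bis(methoxymethoxy)-3-(3-methylbut-2-enyl)phenyl]ethanone, via the ortho aryllithium 7 (not isolated), via the lithium hemiaminal alkoxide 8 (not isolated)
Conditions: s-BuLi (1.2 equiv), TMEDA, THF, −78 → −40 °C; then 6, −78 °C; aq. NH4Cl at −78 °C
Reagents that add atoms: none
Why: Second directed ortho-metalation followed by Weinreb amide acylation: OMOM directs more strongly than OMe, and C5 is the only free position ortho to an OMOM group, so the kinetic base at low temperature should lithiate there and leave the benzylic–allylic CH2 alone. The chelated adduct 8 releases the α-chloro ketone only on quench, so there is no over-addition and no electrophilic halogen ever meets the prenyl alkene.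

Step 4
Reactants: 10 2,4-dihydroxybenzaldehyde
Product: 11 2-hydroxy-4-(methoxymethoxy)benzaldehyde
Conditions: MOMCl (1.05 equiv), K2CO3, acetone, 0 °C → rt
Reagents that add atoms: chloromethyl methyl ether (MOMCl), COCCl
Why: Selective Williamson-type alkylation of the 4-hydroxyl, which is the more acidic and is not hydrogen-bonded. The 2-hydroxyl is chelated to the aldehyde and should stay free.

Step 5
Reactants: 9 2-chloro-1-[5-methoxy-2,4-bis(methoxymethoxy)-3-(3-methylbut-2-enyl)phenyl]ethanone; 11 2-hydroxy-4-(methoxymethoxy)benzaldehyde
Product: 12 2-{2-[5-methoxy-2,4-bis(methoxymethoxy)-3-(3-methylbut-2-enyl)phenyl]-2-oxoethoxy}-4-(methoxymethoxy)benzaldehyde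
Conditions: K2CO3 (1.5 equiv), NaI (10 mol %), acetone, rt
Reagents that add atoms: none
Why: Williamson ether synthesis with Finkelstein activation of the α-chloro ketone by iodide. Weak base at room temperature should keep the product from the Rap–Stoermer aldol condensation that sets in on heating.

Step 6
Reactants: 12 2-{2-[5-methoxy-2,4-bis(methoxymethoxy)-3-(3-methylbut-2-enyl)phenyl]-2-oxoethoxy}-4-(methoxymethoxy)benzaldehyde
Product: 13 rac-3-hydroxy-3-[5-methoxy-2,4-bis(methoxymethoxy)-3-(3-methylbut-2-enyl)phenyl]-7-(methoxymethoxy)chroman-4-one
Conditions: 2-(pentafluorophenyl)-6,7-dihydro-5H-pyrrolo[2,1-c][1,2,4]triazol-2-ium tetrafluoroborate (20 mol %), Et3N (20 mol %), toluene (0.05 M), 25–40 °C, argon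
Reagents that add atoms: none
Why: The amine deprotonates the triazolium salt to the carbene, which adds to the aldehyde of 12; proton transfer gives the enaminol (Breslow intermediate), whose carbon, the future C4, attacks the tethered ketone carbonyl, the future C3, and proton transfer with loss of the carbene releases α-hydroxy ketone 13. The closest known reaction type is the carbene-catalysed intramolecular crossed aldehyde–ketone benzoin reaction of 2-(2-oxo-2-arylethoxy)benzaldehydes to 3-aryl-3-hydroxychroman-4-ones. Ring C (O1, C2, C3, C4, C4a, C8a) closes in the 6-exo-trig mode, the attacked C=O oxygen staying outside the ring. The new stereocentre C3 is formed without control by the achiral catalyst, as a racemate, which is acceptable because step 7 removes it. The donor and acceptor roles are fixed by the substrate: only the aldehyde, which has no α-hydrogen, can form the enaminol, and the ketone can only accept. Ring closure should beat intermolecular benzoin coupling because the ether tether holds the ketone within reach of a six-membered transition state and the solution is dilute. The competing base-induced aldol condensation of the aryloxymethyl ketone onto the aldehyde is held back by pairing an acidic N-pentafluorophenyl triazolium salt with only a substoichiometric tertiary amine, and the α-aryloxy group activates the otherwise electron-rich ketone by induction.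

Step 7
Reactants: 13 rac-3-hydroxy-3-[5-methoxy-2,4-bis(methoxymethoxy)-3-(3-methylbut-2-enyl)phenyl]-7-(methoxymethoxy)chroman-4-one
Product: 14 3-[5-methoxy-2,4-bis(methoxymethoxy)-3-(3-methylbut-2-enyl)phenyl]-7-(methoxymethoxy)chromen-4-one
Conditions: methyl N-(triethylammoniosulfonyl)carbamate (Burgess reagent, 2 equiv), toluene, 60 °C
Reagents that add atoms: none
Why: Burgess dehydration: the tertiary alcohol forms a sulfamate ester that undergoes syn-elimination, and since only C2 carries β-hydrogens only the C2=C3 alkene can form, driven by the conjugated 4-pyranone. The neutral conditions should spare the acetals and the prenyl group, and the stereocentre is erased.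

Step 8
Reactants: 14 3-[5-methoxy-2,4-bis(methoxymethoxy)-3-(3-methylbut-2-enyl)phenyl]-7-(methoxymethoxy)chromen-4-one
Product: 15 piscisoflavone A, 3-[2,4-dihydroxy-5-methoxy-3-(3-methylbut-2-enyl)phenyl]-7-hydroxychromen-4-one
Conditions: HCl (about 1 M) in MeOH–THF, 25–40 °C
Reagents that add atoms: none
Why: Acid-catalysed acetal exchange with methanol cleaves the three aryl methoxymethyl ethers. Dilute acid at mild temperature should leave the prenyl group uncyclised and the chromone and aryl methyl ether untouched.

## Compound list

1 | 4-methoxyresorcinol (4-methoxybenzene-1,3-diol) | COc1ccc(O)cc1O | starting material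
2 | 1-methoxy-2,4-bis(methoxymethoxy)benzene | COc1ccc(OCOC)cc1OCOC | intermediate
3 | prenyl bromide (1-bromo-3-methylbut-2-ene) | CC(C)=CCBr | starting material
4 | [3-methoxy-2,6-bis(methoxymethoxy)phenyl]lithium | [Li]c1c(OCOC)ccc(OC)c1OCOC | intermediate
5 | 1-methoxy-2,4-bis(methoxymethoxy)-3-(3-methylbut-2-enyl)benzene | COc1ccc(OCOC)c(CC=C(C)C)c1OCOC | intermediate
6 | 2-chloro-N-methoxy-N-methylacetamide | CON(C)C(=O)CCl | starting material
7 | [5-methoxy-2,4-bis(methoxymethoxy)-3-(3-methylbut-2-enyl)phenyl]lithium | [Li]c1cc(OC)c(OCOC)c(CC=C(C)C)c1OCOC | intermediate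
8 | lithium 2-chloro-1-[methoxy(methyl)amino]-1-[5-methoxy-2,4-bis(methoxymethoxy)-3-(3-methylbut-2-enyl)phenyl]ethanolate (racemic) | [Li]OC(CCl)(N(C)OC)c1cc(OC)c(OCOC)c(CC=C(C)C)c1OCOC | intermediate
9 | 2-chloro-1-[5-methoxy-2,4-bis(methoxymethoxy)-3-(3-methylbut-2-enyl)phenyl]ethanone | COc1cc(C(=O)CCl)c(OCOC)c(CC=C(C)C)c1OCOC | intermediate
10 | 2,4-dihydroxybenzaldehyde | O=Cc1ccc(O)cc1O | starting material
11 | 2-hydroxy-4-(methoxymethoxy)benzaldehyde | COCOc1ccc(C=O)c(O)c1 | intermediate
12 | 2-{2-[5-methoxy-2,4-bis(methoxymethoxy)-3-(3-methylbut-2-enyl)phenyl]-2-oxoethoxy}-4-(methoxymethoxy)benzaldehyde | O=Cc1ccc(OCOC)cc1OCC(=O)c1cc(OC)c(OCOC)c(CC=C(C)C)c1OCOC | intermediate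
13 | rac-3-hydroxy-3-[5-methoxy-2,4-bis(methoxymethoxy)-3-(3-methylbut-2-enyl)phenyl]-7-(methoxymethoxy)chroman-4-one (racemic at C3) | COCOc1ccc2C(=O)C(O)(c3cc(OC)c(OCOC)c(CC=C(C)C)c3OCOC)COc2c1 | intermediate
14 | 3-[5-methoxy-2,4-bis(methoxymethoxy)-3-(3-methylbut-2-enyl)phenyl]-7-(methoxymethoxy)chromen-4-one | COCOc1ccc2c(=O)c(-c3cc(OC)c(OCOC)c(CC=C(C)C)c3OCOC)coc2c1 | intermediate
15 | piscisoflavone A, 3-[2,4-dihydroxy-5-methoxy-3-(3-methylbut-2-enyl)phenyl]-7-hydroxychromen-4-one | COc1cc(-c2coc3cc(O)ccc3c2=O)c(O)c(CC=C(C)C)c1O | target

## Step count and least certain steps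

Total step count: 8. Longest linear sequence: 7 steps (steps 1, 2, 3, 5, 6, 7, 8); step 4 is a one-step branch that joins at step 5.

**Step 6 (key step).** The most likely failure is that base-promoted enolisation of the aryloxymethyl ketone and aldol condensation onto the aldehyde (benzofuran formation) outrun the carbene pathway. The other is that the enaminol forms reversibly but does not add to the electron-rich, ortho-substituted ketone, so that intermolecular benzoin coupling takes over.

Fallback, from 5 back to the route at 14: ring C is bought as a chromone and the C3–C1' bond is made instead of C3–C4.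
- Compound 5 is lithiated as in step 3 and quenched with 2-isopropoxy-4,4,5,5-tetramethyl-1,3,2-dioxaborolane to give 2-[5-methoxy-2,4-bis(methoxymethoxy)-3-(3-methylbut-2-enyl)phenyl]-4,4,5,5-tetramethyl-1,3,2-dioxaborolane F1.
- Separately, 1-(2,4-dihydroxyphenyl)ethanone F2 is protected at the 4-hydroxyl as in step 4 to 1-[2-hydroxy-4-(methoxymethoxy)phenyl]ethanone F3.
- F3 is condensed with N,N-dimethylformamide dimethyl acetal to (E)-3-(dimethylamino)-1-[2-hydroxy-4-(methoxymethoxy)phenyl]prop-2-en-1-one F4, which is cyclised with I2 and pyridine in CHCl3 to 3-iodo-7-(methoxymethoxy)chromen-4-one F5.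
- Suzuki–Miyaura coupling of F1 with F5 (Pd(PPh3)4, K2CO3, dioxane–water, 80 °C) should give 14.

**Step 3.** The most likely failure is deprotonation at the benzylic–allylic CH2 of the prenyl group, or ortho to the methoxy group, instead of ortho to the C4 OMOM group. Proton transfer from the CH2Cl group of 6 to the aryllithium is a further loss.

Fallback, from 1 back to the route at 12: the acyl position is fixed by electrophilic substitution on the free resorcinol.
- Compound 1 is acetylated (AcOH, BF3·OEt2, 90 °C) ortho to one hydroxyl and para to the other to give 1-(2,4-dihydroxy-5-methoxyphenyl)ethanone F6.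
- C-Alkylation with 3 (aqueous KOH, 0 °C → rt) at the only free activated carbon, between the hydroxyls, gives 1-[2,4-dihydroxy-5-methoxy-3-(3-methylbut-2-enyl)phenyl]ethanone F7; O-alkylation is the expected loss.
- NaH and MOMCl give 1-[5-methoxy-2,4-bis(methoxymethoxy)-3-(3-methylbut-2-enyl)phenyl]ethanone F8.
- LiHMDS and Me3SiCl at −78 °C give the silyl enol ether trimethyl({1-[5-methoxy-2,4-bis(methoxymethoxy)-3-(3-methylbut-2-enyl)phenyl]ethenyl}oxy)silane F9.
- N-Bromosuccinimide in THF at −78 °C, where the enol ether should react far faster than the prenyl alkene, gives 2-bromo-1-[5-methoxy-2,4-bis(methoxymethoxy)-3-(3-methylbut-2-enyl)phenyl]ethanone F10.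
- F10 alkylates 11 under the conditions of step 5 to give 12.

**Step 5.** The most likely failure is aldol condensation of the new aryloxymethyl ketone with the neighbouring aldehyde under carbonate (Rap–Stoermer benzofuran formation), favoured if the hydrogen-bonded phenol alkylates slowly and the mixture has to be warmed.

Fallback, from 11 back to the route at 12: the aldehyde is absent while the ether is made.
- NaBH4 in MeOH reduces 11 to 2-(hydroxymethyl)-5-(methoxymethoxy)phenol F11.
- The phenol of F11 is alkylated with 9 (K2CO3, NaI, acetone) to 2-[2-(hydroxymethyl)-5-(methoxymethoxy)phenoxy]-1-[5-methoxy-2,4-bis(methoxymethoxy)-3-(3-methylbut-2-enyl)phenyl]ethanone F12.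
- MnO2 in CH2Cl2 at rt oxidises the benzylic alcohol of F12 to the aldehyde 12 under neutral conditions.

**Step 7.** The most likely failure is slow sulfamate formation at the hindered tertiary α-ketol, or ionisation of the sulfamate followed by capture at nitrogen or a 1,2-shift instead of loss of the C2 proton.

Fallback, from 13 directly to 15, bypassing 14: 13 is warmed in methanolic HCl (1–3 M, 50–60 °C). The acetals should fall first to rac-3-[2,4-dihydroxy-5-methoxy-3-(3-methylbut-2-enyl)phenyl]-3,7-dihydroxychroman-4-one F13. Its 2',4'-dihydroxyaryl group stabilises the C3 cation formed on loss of water, and loss of a C2 proton gives 15. The price is exposure of the prenyl group to warm acid.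

## Further compounds

F1 | step 6 | 2-[5-methoxy-2,4-bis(methoxymethoxy)-3-(3-methylbut-2-enyl)phenyl]-4,4,5,5-tetramethyl-1,3,2-dioxaborolane | COc1cc(B2OC(C)(C)C(C)(C)O2)c(OCOC)c(CC=C(C)C)c1OCOC
F2 | step 6 | 1-(2,4-dihydroxyphenyl)ethanone | CC(=O)c1ccc(O)cc1O
F3 | step 6 | 1-[2-hydroxy-4-(methoxymethoxy)phenyl]ethanone | CC(=O)c1ccc(OCOC)cc1O
F4 | step 6 | (E)-3-(dimethylamino)-1-[2-hydroxy-4-(methoxymethoxy)phenyl]prop-2-en-1-one | CN(C)/C=C/C(=O)c1ccc(OCOC)cc1O
F5 | step 6 | 3-iodo-7-(methoxymethoxy)chromen-4-one | COCOc1ccc2c(=O)c(I)coc2c1
F6 | step 3 | 1-(2,4-dihydroxy-5-methoxyphenyl)ethanone | COc1cc(C(C)=O)c(O)cc1O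
F7 | step 3 | 1-[2,4-dihydroxy-5-methoxy-3-(3-methylbut-2-enyl)phenyl]ethanone | COc1cc(C(C)=O)c(O)c(CC=C(C)C)c1O
F8 | step 3 | 1-[5-methoxy-2,4-bis(methoxymethoxy)-3-(3-methylbut-2-enyl)phenyl]ethanone | COc1cc(C(C)=O)c(OCOC)c(CC=C(C)C)c1OCOC
F9 | step 3 | trimethyl({1-[5-methoxy-2,4-bis(methoxymethoxy)-3-(3-methylbut-2-enyl)phenyl]ethenyl}oxy)silane | COc1cc(C(=C)O[Si](C)(C)C)c(OCOC)c(CC=C(C)C)c1OCOC
F10 | step 3 | 2-bromo-1-[5-methoxy-2,4-bis(methoxymethoxy)-3-(3-methylbut-2-enyl)phenyl]ethanone | COc1cc(C(=O)CBr)c(OCOC)c(CC=C(C)C)c1OCOC
F11 | step 5 | 2-(hydroxymethyl)-5-(methoxymethoxy)phenol | COCOc1ccc(CO)c(O)c1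
F12 | step 5 | 2-[2-(hydroxymethyl)-5-(methoxymethoxy)phenoxy]-1-[5-methoxy-2,4-bis(methoxymethoxy)-3-(3-methylbut-2-enyl)phenyl]ethanone | OCc1ccc(OCOC)cc1OCC(=O)c1cc(OC)c(OCOC)c(CC=C(C)C)c1OCOC
F13 | step 7 | rac-3-[2,4-dihydroxy-5-methoxy-3-(3-methylbut-2-enyl)phenyl]-3,7-dihydroxychroman-4-one | COc1cc(C2(O)COc3cc(O)ccc3C2=O)c(O)c(CC=C(C)C)c1O
A1 | alternative 1 | 3-[2-hydroxy-5-methoxy-4-(methoxymethoxy)-3-(3-methylbut-2-enyl)phenyl]-7-(methoxymethoxy)chromen-4-one | COCOc1ccc2c(=O)c(-c3cc(OC)c(OCOC)c(CC=C(C)C)c3O)coc2c1
A2 | alternative 1 | 3-ethynyl-7-(methoxymethoxy)chromen-4-one | COCOc1ccc2c(=O)c(C#C)coc2c1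
A3 | alternative 1 | pentacarbonyl[(2Z)-1-methoxy-2-(methoxymethoxy)-6-methylhepta-2,5-dien-1-ylidene]chromium | COC(=[Cr](=C=O)(=C=O)(=C=O)(=C=O)=C=O)/C(OCOC)=C/CC=C(C)C
A4 | alternative 2 | 6-{2-[2,4-bis(methoxymethoxy)phenyl]-2-oxoethyl}-3-hydroxy-4-methoxy-2-(3-methylbut-2-enyl)phenyl acetate | COCOc1ccc(C(=O)Cc2cc(OC)c(O)c(CC=C(C)C)c2OC(C)=O)c(OCOC)c1
A5 | alternative 2 | rac-1-[2,4-bis(methoxymethoxy)phenyl]-3-[(E)-2-methoxyethenyl]-8-methyl-1-oxonon-7-en-4-yn-3-yl acetate | CO/C=C/C(OC(C)=O)(CC(=O)c1ccc(OCOC)cc1OCOC)C#CCC=C(C)C
A6 | alternative 3 | 5-bromo-3-[5-methoxy-2,4-bis(methoxymethoxy)-3-(3-methylbut-2-enyl)phenyl]-7-(methoxymethoxy)chromen-4-one | COCOc1cc(Br)c2c(=O)c(-c3cc(OC)c(OCOC)c(CC=C(C)C)c3OCOC)coc2c1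
A7 | alternative 3 | methyl 3-hydroxy-2-[5-methoxy-2,4-bis(methoxymethoxy)-3-(3-methylbut-2-enyl)phenyl]prop-2-enoate (enol form of the formyl ester, geometry not fixed) | COC(=O)C(=CO)c1cc(OC)c(OCOC)c(CC=C(C)C)c1OCOC
A8 | alternative 3 | 2-bromo-4-(methoxymethoxy)-6-(trimethylsilyl)phenyl trifluoromethanesulfonate | COCOc1cc(Br)c(OS(=O)(=O)C(F)(F)F)c([Si](C)(C)C)c1
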